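## Structural features

The target is an oxolane (ring atoms O1, C2, C3, C4, C5; this numbering is kept for every oxolane below) with a 3,4,5-trimethoxyphenyl group on C2, a hydroxymethyl group on C3 and a 3,4,5-trimethoxybenzoyl group on C4, while C5 is an unsubstituted CH2 next to O1. Its three stereocentres are contiguous and are (2S,3S,4R): the aryl and CH2OH groups are cis, the CH2OH and aroyl groups are trans. C4 is α to the ketone and β to the ring oxygen, so it can epimerise and the ring can open by retro-oxa-Michael reaction under base; its configuration is, however, the thermodynamically preferred one and can be reached by equilibration. The C2–O1 bond is the benzylic ether of an electron-rich arene and may ionise under strong acid, which would drain the less stable 2,3-cis arrangement; this cis pair, next to an epimerisable centre, is the real difficulty. The primary alcohol would interfere with Lewis acids and organometallic reagents and must stay masked until the end. Read as O1–C2(aryl)–C3–C4(acyl)–C5H2, the ring is a 4-acyl oxolane, the product pattern of a Prins cyclisation ended by a ring-contracting pinacol shift: the cis C2/C3 pair corresponds to a Z-alkene, the acyl carbon on C4 to the carbinol carbon of an allylic 1,2-diol, and C5 to its CH2O carbon. A re-derivation of all descriptors shows that a (4R)-4-alkenyl-1,3-dioxolane leads to the 2S,3S series, so no structure had to be corrected.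

## Logic of the disconnections

15 ⇒ 14. Cut: the O–Si bond on the primary alcohol. The hydroxyl is unveiled last because it would quench the organometallic reagent and bind the Lewis acid. Nothing is gained in skeleton, but the earlier steps are freed of a protic group. The forward step must be neither basic enough to enolise C4 or open the β-alkoxy ketone nor acidic enough to ionise C2–O1.

14 ⇒ 13 ⇒ 10 + 11 (through 12). Cut: the bond between the carbonyl carbon and its arene, after stepping back from ketone to carbinol. An aryl carbinol on this carbon would be tertiary and benzylic in the cationic key step and would ionise, so the second arene is added afterwards to a formyl group. This removes one arene and the ketone. The forward steps need clean 1,2-addition of 12 to an enolisable β-alkoxy aldehyde and a mild oxidation; the carbinol configuration does not matter.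

10 ⇒ 9. Formal cut: the C4–H bond, that is, inversion at C4. The key step can only place the formyl group cis to the C3 substituent, whereas the target needs it trans; C4 is enolisable and trans is favoured. The stereochemical problem shrinks to C2 and C3. The forward step needs equilibration without ring opening or aldol reaction.

9 ⇒ 8. Cuts: C2–C3 and C4–C5, with the formyl carbon reconnected to C5 as a carbinol. Both bonds, the ring and all three stereocentres go back to one stereocentre, one Z-alkene and an acetal. The forward step needs regioselective ionisation, a chair-controlled 6-endo closure and a ring-contracting shift, all in the presence of an allylic silyl ether.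

8 ⇒ 7 + 6. Cuts: the two acetal C–O bonds. The acetal carbon loses its configuration in the key step, so both epimers serve and no selectivity is asked for. The forward step needs mild acid that leaves the Z-allylic silyl ether alone.

7 ⇒ 5 ⇒ 4. Cuts: the O–Si bond and the change of diol protection. The diol is carried as its acetonide so that only the allylic hydroxyl is silylated. The forward steps need a silyl group that survives acetonide removal and SnCl4, and is bulky and non-participating.

4 ⇒ 3 ⇒ 2. Cut: the Cα=Cβ double bond, after stepping back from allylic alcohol to ester. The Z geometry that later becomes the cis C2/C3 pair is set by olefination of an α-alkoxy aldehyde. The forward step needs high Z-selectivity without epimerising the α-centre.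

2 ⇒ 1. Change of oxidation level only. The single controlling stereocentre is bought in enantiopure form. Asymmetric dihydroxylation of a terminal vinyl alkyne followed by semihydrogenation would reach 7 in as many steps, but such terminal alkenes are not reliably dihydroxylated with high enantioselectivity and a gaseous vinyl halide would be needed.

## Other disconnections considered

Alternative 1: Cut O1–C5 and C3–C4, which divides the ring into the aryl propargylic alcohol A2, the aroylacetate A3 and a one-carbon unit for C5.
- Forward key step: the alkoxide of A2 adds to the 2-aroylacrylate formed in the flask from A3 (oxa-Michael, O1–C5). The keto ester enolate then closes 5-exo-dig onto the CuI-activated alkyne (Conia-ene type, C3–C4) to give the 3-methylidene oxolane A1.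
- In its favour: both arenes, the ketone at its final oxidation level and all ring atoms are assembled in one convergent operation. Only C2 must be set beforehand. The closure is a favoured exo mode, and the basic medium never generates an electron-rich benzylic cation.
- Against it here: C3 is created later by hydroboration of the exocyclic alkene. Attack away from the C2 aryl must be won against two large groups on quaternary C4, and in the presence of an aryl ketone. The ester must then be removed, and once C4 bears hydrogen the β,γ-unsaturated ketone can move into conjugation. The acrylate may polymerise and its oxa-Michael adduct can revert.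
- Comparison: in step count and convergence this alternative is the better one (about five operations from 6 against ten). It is the equal of the chosen plan in leaving C4 to thermodynamic control. The chosen plan is stronger in stereochemistry, because C2 and C3 are set together in one chair transition state from a pool-derived centre, and it avoids a borane next to the ketone.

Alternative 2: Cut C3–C4, read as the bond made by a 1,2-shift, so the oxolane is traced back to the six-membered hydroxy mesylate A5, whose oxane ring would come from a hetero-Diels–Alder reaction of 6.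
- Forward key step: KOt-Bu deprotonates the tertiary aryl carbinol of A5. Ring carbon C3 migrates to the mesylate-bearing carbon with inversion, mesylate leaves, and the carbinol carbon becomes the aryl ketone of A4, the tert-butyldimethylsilyl ether of the target.
- In its favour: the shift is stereospecific, so C4 is fixed by the mesylate configuration and not by an equilibrium. The aryl ketone appears directly. C2 could be set by a catalytic enantioselective cycloaddition. A4 is one desilylation from the target, an end game equal to the chosen one.
- Against it here: A5 requires three further contiguous positions to be dressed on the cycloadduct, which is a long linear sequence. The tertiary benzylic carbinol of an electron-rich arene is exposed to ionisation during mesylation. The aryl group on the carbinol carbon competes with the ring carbon as migrating group, and only an equatorial mesylate aligns the ring bond. The strong base meets a β-alkoxy ketone product.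
- Comparison: both plans contract a six- to a five-membered ring by a pinacol-type shift. The alternative is better in that its shift is anionic and stereospecific at C4, and equal in the last deprotection. It is clearly worse in step economy, since ring formation, substitution and contraction are separate, whereas the chosen cascade makes two bonds, the ring and three stereocentres in one step.

Alternative 3: Cut C2–C3 and the acyl C–O bond O1–C5, giving 6 and the enal A7 as components.
- Forward key step: a chiral triazolium-derived carbene turns A7 into a homoenolate equivalent. Its β-carbon attacks 6 (C2–C3) and the new alkoxide acylates on the acyl azolium (O1–C5), releasing the cis lactone A6.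
- In its favour: it is catalytic and metal-free and uses two simple achiral components. Like the chosen step it makes two bonds, one ring and the cis C2/C3 pair at once, and it reaches the ring in fewer steps; on that count it is the better one.
- Against it here: C5 arrives as a lactone carbonyl and must be reduced to CH2 beside two ionisable benzylic C–O bonds. The C4 aroyl group is missing and must be added through the lactone enolate before that reduction. The γ-silyloxy group of A7 can be expelled from the carbene adduct. Electron-rich aryl aldehydes are poor partners for homoenolates, and cis and enantioselectivity are not secure.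
- Comparison: the anionic mechanism avoids the Lewis acid, which is an advantage. The product, however, has the wrong oxidation level at C5 and lacks the C4 carbon substituent, whereas the chosen step delivers C5 as CH2 with the carbonyl carbon already on C4. After ring formation the alternative needs at least as many steps with harder chemoselectivity, so overall step economy is equal at best.

Key step: step 6

Remark: 8 forms as a mixture of epimers at the acetal carbon and is used as such, because that carbon becomes planar in step 6; 1 is taken as enantiopure commercial material.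

## Route

Step 1
Reactants: 1 [(4R)-2,2-dimethyl-1,3-dioxolan-4-yl]methanol ((R)-solketal)
Product: 2 (4S)-2,2-dimethyl-1,3-dioxolane-4-carbaldehyde
Conditions: (COCl)2, DMSO, CH2Cl2, −78 °C; Et3N, −78 → 0 °C; filtered through silica, used at once
Reagents that add atoms: none
Why: Swern oxidation of a primary alcohol; the base-sensitive α-alkoxy aldehyde is made cold and carried on at once so the stereocentre is not eroded (the descriptor changes from R to S only through the priority rules).

Step 2
Reactants: 2 (4S)-2,2-dimethyl-1,3-dioxolane-4-carbaldehyde
Product: 3 methyl (2Z)-3-[(4R)-2,2-dimethyl-1,3-dioxolan-4-yl]prop-2-enoate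
Conditions: (CF3CH2O)2P(O)CH2CO2Me, KN(SiMe3)2, 18-crown-6, THF, −78 °C
Reagents that add atoms: methyl 2-[bis(2,2,2-trifluoroethoxy)phosphoryl]acetate, COC(=O)CP(=O)(OCC(F)(F)F)OCC(F)(F)F
Why: Still–Gennari variant of the Horner–Wadsworth–Emmons olefination; the electron-poor phosphonate under dissociating conditions eliminates quickly from the kinetic adduct and should give the Z-enoate, and the cold, weakly basic medium should leave the α-alkoxy centre intact.

Step 3
Reactants: 3 methyl (2Z)-3-[(4R)-2,2-dimethyl-1,3-dioxolan-4-yl]prop-2-enoate
Product: 4 (2Z)-3-[(4R)-2,2-dimethyl-1,3-dioxolan-4-yl]prop-2-en-1-ol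
Conditions: i-Bu2AlH (2.3 equiv), CH2Cl2, −78 °C; aq. potassium sodium tartrate
Reagents that add atoms: none
Why: 1,2-Reduction of an α,β-unsaturated ester by the aluminium hydride; at −78 °C the Z double bond should not isomerise and the acetonide is inert.

Step 4
Reactants: 4 (2Z)-3-[(4R)-2,2-dimethyl-1,3-dioxolan-4-yl]prop-2-en-1-ol
Product: 5 tert-butyl{[(2Z)-3-[(4R)-2,2-dimethyl-1,3-dioxolan-4-yl]prop-2-en-1-yl]oxy}diphenylsilane
Conditions: TBDPSCl, imidazole, CH2Cl2, 0 °C → rt
Reagents that add atoms: tert-butyl(chloro)diphenylsilane, CC(C)(C)[Si](Cl)(c1ccccc1)c1ccccc1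
Why: Standard silylation of a primary allylic alcohol; the TBDPS ether is non-participating, bulky enough to discourage complexation by SnCl4 and stable to the mild acid of step 5.

Step 5
Reactants: 5 tert-butyl{[(2Z)-3-[(4R)-2,2-dimethyl-1,3-dioxolan-4-yl]prop-2-en-1-yl]oxy}diphenylsilane; 6 3,4,5-trimethoxybenzaldehyde
Product: 8 (4R)-4-[(1Z)-3-(tert-butyldiphenylsilyloxy)prop-1-en-1-yl]-2-(3,4,5-trimethoxyphenyl)-1,3-dioxolane (both epimers at the acetal carbon), via (2R,3Z)-5-(tert-butyldiphenylsilyloxy)pent-3-ene-1,2-diol 7 (not isolated)
Conditions: PPTS (cat.), MeOH, 50 °C; concentrate; then 6, toluene, 4 Å MS, 60 °C; Et3N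
Reagents that add atoms: none
Why: Acid-catalysed methanolysis of the terminal acetonide, then, after removal of the volatile ketal, acetalisation of the freed 1,2-diol with the aldehyde under dehydrating conditions; the carbinol centre is untouched and both acetal epimers converge on one oxocarbenium ion in step 6.

Step 6
Reactants: 8 (4R)-4-[(1Z)-3-(tert-butyldiphenylsilyloxy)prop-1-en-1-yl]-2-(3,4,5-trimethoxyphenyl)-1,3-dioxolane
Product: 9 (2S,3S,4S)-3-[(tert-butyldiphenylsilyloxy)methyl]-2-(3,4,5-trimethoxyphenyl)oxolane-4-carbaldehyde (all-cis)
Conditions: SnCl4 (1.5 equiv), CH2Cl2, −78 → −20 °C; Et3N, aq. NaHCO3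
Reagents that add atoms: none
Why: SnCl4 complexes the acetal and opens it on the side of the secondary allylic oxygen, which stays as a tin alkoxide, so the aryl-stabilised (E)-oxocarbenium ion sits on the primary oxygen. The distal carbon of the Z-alkene attacks the oxocarbenium carbon in a 6-endo-trig Prins closure through a chair, forming C2–C3 and an oxanyl cation at the former proximal alkene carbon. A pinacol-type 1,2-shift of the ring CH2–O carbon from the carbinol carbon to this cation, pushed by the tin alkoxide, forms C4–C5 and turns the carbinol carbon into the formyl group; the oxolane thus arises by contraction of the six-membered ring and not by a direct five-membered closure (a 2-oxonia-Cope/aldol path would need a 5-endo-trig closure and would pass through the same chair in any case). The closest known reaction type is the Lewis acid promoted Prins–pinacol rearrangement of 4-alkenyl-1,3-dioxolanes to 3-acyl tetrahydrofurans, including secondary allylic carbinols that end as formyl groups. C2 and C3 are set relative to each other by the chair: the aryl group of the (E)-oxocarbenium ion is equatorial and the Z-substituent CH2OSi is forced axial, hence cis. Their absolute configuration comes from the (4R)-carbinol centre, whose tin alkoxide takes the equatorial site so that only hydrogen faces the axial Z-substituent (allylic 1,3-strain), which exposes one alkene face and gives 2S,3S; C4 is set by the migrating carbon arriving on the cation face it already flanks, which places the formyl group cis (4S), and step 7 corrects this centre. The step needs regioselective ionisation (the opposite C–O cleavage is reversible and offers only a disfavoured 5-endo closure), an alkyl shift faster than 1,2-hydride shift or chloride capture (the intramolecular, alkoxide-driven shift is expected to win), and survival of the allylic silyl ether (bulky, non-participating TBDPS group and low temperature). Both acetal epimers give the same oxocarbenium ion.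

Step 7
Reactants: 9 (2S,3S,4S)-3-[(tert-butyldiphenylsilyloxy)methyl]-2-(3,4,5-trimethoxyphenyl)oxolane-4-carbaldehyde
Product: 10 (2S,3S,4R)-3-[(tert-butyldiphenylsilyloxy)methyl]-2-(3,4,5-trimethoxyphenyl)oxolane-4-carbaldehyde
Conditions: DBU (0.3 equiv), CH2Cl2, rt
Reagents that add atoms: none
Why: Base-mediated epimerisation of the aldehyde α-carbon through its enolate; the all-cis isomer loses the eclipsing formyl/CH2OSi interaction, so the equilibrium should lie on the 3,4-trans (4R) side, while C2 and C3 are not acidic and stay fixed.

Step 8
Reactants: 10 (2S,3S,4R)-3-[(tert-butyldiphenylsilyloxy)methyl]-2-(3,4,5-trimethoxyphenyl)oxolane-4-carbaldehyde; 11 5-bromo-1,2,3-trimethoxybenzene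
Product: 13 {(2S,3S,4R)-3-[(tert-butyldiphenylsilyloxy)methyl]-2-(3,4,5-trimethoxyphenyl)oxolan-4-yl}(3,4,5-trimethoxyphenyl)methanol (both carbinol epimers), via (3,4,5-trimethoxyphenyl)magnesium bromide 12 (not isolated)
Conditions: 11, Mg, I2 (cat.), THF, 45 °C; then 10, THF, −78 → −20 °C; aq. NH4Cl
Reagents that add atoms: none
Why: Grignard formation from the aryl bromide and 1,2-addition to the aldehyde at low temperature; the new carbinol configuration is immaterial because step 9 removes it, and C4 already holds its preferred configuration.

Step 9
Reactants: 13 {(2S,3S,4R)-3-[(tert-butyldiphenylsilyloxy)methyl]-2-(3,4,5-trimethoxyphenyl)oxolan-4-yl}(3,4,5-trimethoxyphenyl)methanol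
Product: 14 {(2S,3S,4R)-3-[(tert-butyldiphenylsilyloxy)methyl]-2-(3,4,5-trimethoxyphenyl)oxolan-4-yl}(3,4,5-trimethoxyphenyl)methanone
Conditions: Dess–Martin periodinane, CH2Cl2, 0 °C → rt
Reagents that add atoms: none
Why: Dess–Martin oxidation of the secondary benzylic alcohol to the aryl ketone under nearly neutral conditions; C4 stays in the favoured trans arrangement.

Step 10
Reactants: 14 {(2S,3S,4R)-3-[(tert-butyldiphenylsilyloxy)methyl]-2-(3,4,5-trimethoxyphenyl)oxolan-4-yl}(3,4,5-trimethoxyphenyl)methanone
Product: 15 [(2S,3S,4R)-3-(hydroxymethyl)-2-(3,4,5-trimethoxyphenyl)oxolan-4-yl](3,4,5-trimethoxyphenyl)methanone (target)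
Conditions: Bu4NF, AcOH (1:1), THF, 0 °C → rt
Reagents that add atoms: none
Why: Fluoride cleavage of the silyl ether; the acetic acid buffer suppresses enolisation at C4 and retro-oxa-Michael opening of the β-alkoxy ketone, and the γ-hydroxy ketone cannot close to a hemiketal without a trans-fused bicycle.

## Compound list

1 | [(4R)-2,2-dimethyl-1,3-dioxolan-4-yl]methanol | CC1(C)OC[C@@H](CO)O1 | starting material
2 | (4S)-2,2-dimethyl-1,3-dioxolane-4-carbaldehyde | CC1(C)OC[C@@H](C=O)O1 | intermediate
3 | methyl (2Z)-3-[(4R)-2,2-dimethyl-1,3-dioxolan-4-yl]prop-2-enoate | COC(=O)/C=C\[C@@H]1COC(C)(C)O1 | intermediate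
4 | (2Z)-3-[(4R)-2,2-dimethyl-1,3-dioxolan-4-yl]prop-2-en-1-ol | OC/C=C\[C@@H]1COC(C)(C)O1 | intermediate
5 | tert-butyl{[(2Z)-3-[(4R)-2,2-dimethyl-1,3-dioxolan-4-yl]prop-2-en-1-yl]oxy}diphenylsilane | CC(C)(C)[Si](c1ccccc1)(c1ccccc1)OC/C=C\[C@@H]1COC(C)(C)O1 | intermediate
6 | 3,4,5-trimethoxybenzaldehyde | COc1cc(C=O)cc(OC)c1OC | starting material
7 | (2R,3Z)-5-(tert-butyldiphenylsilyloxy)pent-3-ene-1,2-diol | OC[C@H](O)/C=C\CO[Si](c1ccccc1)(c1ccccc1)C(C)(C)C | intermediate (not isolated)
8 | (4R)-4-[(1Z)-3-(tert-butyldiphenylsilyloxy)prop-1-en-1-yl]-2-(3,4,5-trimethoxyphenyl)-1,3-dioxolane (cis-(2S,4R) epimer drawn; the (2R,4R) epimer forms with it and is used too) | CC(C)(C)[Si](c1ccccc1)(c1ccccc1)OC/C=C\[C@@H]1CO[C@H](c2cc(OC)c(OC)c(OC)c2)O1 | intermediate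
9 | (2S,3S,4S)-3-[(tert-butyldiphenylsilyloxy)methyl]-2-(3,4,5-trimethoxyphenyl)oxolane-4-carbaldehyde (all-cis) | O=C[C@@H]1CO[C@H](c2cc(OC)c(OC)c(OC)c2)[C@@H]1CO[Si](c1ccccc1)(c1ccccc1)C(C)(C)C | intermediate
10 | (2S,3S,4R)-3-[(tert-butyldiphenylsilyloxy)methyl]-2-(3,4,5-trimethoxyphenyl)oxolane-4-carbaldehyde (2,3-cis, 3,4-trans) | O=C[C@H]1CO[C@H](c2cc(OC)c(OC)c(OC)c2)[C@@H]1CO[Si](c1ccccc1)(c1ccccc1)C(C)(C)C | intermediate
11 | 5-bromo-1,2,3-trimethoxybenzene | COc1cc(Br)cc(OC)c1OC | starting material
12 | (3,4,5-trimethoxyphenyl)magnesium bromide | COc1cc([Mg]Br)cc(OC)c1OC | intermediate (not isolated)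
13 | {(2S,3S,4R)-3-[(tert-butyldiphenylsilyloxy)methyl]-2-(3,4,5-trimethoxyphenyl)oxolan-4-yl}(3,4,5-trimethoxyphenyl)methanol (both carbinol epimers) | OC(c1cc(OC)c(OC)c(OC)c1)[C@H]1CO[C@H](c2cc(OC)c(OC)c(OC)c2)[C@@H]1CO[Si](c1ccccc1)(c1ccccc1)C(C)(C)C | intermediate
14 | {(2S,3S,4R)-3-[(tert-butyldiphenylsilyloxy)methyl]-2-(3,4,5-trimethoxyphenyl)oxolan-4-yl}(3,4,5-trimethoxyphenyl)methanone | O=C(c1cc(OC)c(OC)c(OC)c1)[C@H]1CO[C@H](c2cc(OC)c(OC)c(OC)c2)[C@@H]1CO[Si](c1ccccc1)(c1ccccc1)C(C)(C)C | intermediate
15 | [(2S,3S,4R)-3-(hydroxymethyl)-2-(3,4,5-trimethoxyphenyl)oxolan-4-yl](3,4,5-trimethoxyphenyl)methanone | COc1cc(C(=O)[C@H]2CO[C@H](c3cc(OC)c(OC)c(OC)c3)[C@@H]2CO)cc(OC)c1OC | target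

## Step count and least certain steps

Total step count: 10. Longest linear sequence: 10 steps (1 → 15); 6 enters in step 5 and 11 in step 8.

Step 6 (key step).
- What may go wrong: ionisation may stall or run in the unproductive direction. The Z-alkene is deactivated by its allylic oxygen and may be too slow to capture the aryl-stabilised oxocarbenium ion before the silyl ether or the electron-rich arene reacts. A 1,2-hydride shift or chloride capture may compete with the ring-contracting shift. Closure through a boat or an axial-alkoxide chair would erode the enantiomeric purity.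
- Fallback (anionic ring construction in place of the cationic cascade; sets out from 6, returns at 15): addition of ethynylmagnesium bromide to 6 and lipase-catalysed acylative resolution, in which the (S)-alcohol is expected to react slowly, would give (1S)-1-(3,4,5-trimethoxyphenyl)prop-2-yn-1-ol F1. Its alkoxide (KOt-Bu, cat.) would add to the 2-aroylacrylate generated in the flask from A3, and CuI-promoted 5-exo-dig carbocyclisation would close methyl (2R)-3-methylidene-4-(3,4,5-trimethoxybenzoyl)-2-(3,4,5-trimethoxyphenyl)oxolane-4-carboxylate F2 (the structure called A1 above; 2R only by the priority rules). Hydroboration with 9-BBN from the face away from the C2 aryl group and oxidation with NaBO3 would give methyl (2S,3S)-3-(hydroxymethyl)-4-(3,4,5-trimethoxybenzoyl)-2-(3,4,5-trimethoxyphenyl)oxolane-4-carboxylate F3. Dealkoxycarbonylation (LiCl, wet DMSO, heat), with C4 settling trans to the hydroxymethyl group, would give 15.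

Step 2.
- What may go wrong: incomplete Z-selectivity, or oligomerisation of the labile α-alkoxy aldehyde before it is olefinated.
- Fallback (geometry fixed by syn-hydrogenation of an alkyne; sets out from 2, returns at 4): Ohira–Bestmann homologation (dimethyl (1-diazo-2-oxopropyl)phosphonate, K2CO3, MeOH) would give (4R)-4-ethynyl-2,2-dimethyl-1,3-dioxolane F4. Lithiation with n-BuLi and trapping with paraformaldehyde would give 3-[(4R)-2,2-dimethyl-1,3-dioxolan-4-yl]prop-2-yn-1-ol F5. Semihydrogenation over Pd/CaCO3 poisoned with Pb(OAc)2 (quinoline, H2) would give 4.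

Step 5.
- What may go wrong: incomplete methanolysis of the acetonide, partial loss of the silyl ether on concentration with acid, or incomplete acetalisation of the electron-rich aldehyde when water is not removed well.
- Fallback (aprotic silyl-transfer acetalisation; sets out from 5, returns at 8): hydrolysis with aqueous AcOH and isolation of 7, then silylation (Me3SiCl, Et3N) to (2R,3Z)-5-(tert-butyldiphenylsilyloxy)-1,2-bis(trimethylsilyloxy)pent-3-ene F6. Reaction of F6 with 6 under catalytic Me3SiOTf at −78 °C would give 8 without protic acid or water removal.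

Step 7.
- What may go wrong: incomplete equilibration, retro-oxa-Michael ring opening, or self-aldol reaction of the aldehyde under base.
- Fallback (epimerisation moved to the ketone stage; sets out from 9, returns at 14): addition of 12 to 9 would give the all-cis carbinol {(2S,3S,4S)-3-[(tert-butyldiphenylsilyloxy)methyl]-2-(3,4,5-trimethoxyphenyl)oxolan-4-yl}(3,4,5-trimethoxyphenyl)methanol F7. Dess–Martin oxidation would give the all-cis ketone {(2S,3S,4S)-3-[(tert-butyldiphenylsilyloxy)methyl]-2-(3,4,5-trimethoxyphenyl)oxolan-4-yl}(3,4,5-trimethoxyphenyl)methanone F8. Equilibration with DBU at the less electrophilic ketone would give 14.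

Step 8.
- What may go wrong: enolisation of the α-branched aldehyde by the basic reagent, β-elimination of the ring oxygen, or slow addition beside the neighbouring substituents.
- Fallback (base-free ketone synthesis; sets out from 10, returns at 14): Pinnick oxidation (NaClO2, NaH2PO4, 2-methylbut-2-ene) would give (2S,3S,4R)-3-[(tert-butyldiphenylsilyloxy)methyl]-2-(3,4,5-trimethoxyphenyl)oxolane-4-carboxylic acid F9. Thioesterification (EtSH, DCC, DMAP) would give S-ethyl (2S,3S,4R)-3-[(tert-butyldiphenylsilyloxy)methyl]-2-(3,4,5-trimethoxyphenyl)oxolane-4-carbothioate F10. Liebeskind–Srogl coupling with (3,4,5-trimethoxyphenyl)boronic acid (Pd2(dba)3, tri(2-furyl)phosphine, Cu(O2CC4H3S), THF, 50 °C) would give 14 directly.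

## Further compounds

F1 | step 6 | (1S)-1-(3,4,5-trimethoxyphenyl)prop-2-yn-1-ol | C#C[C@H](O)c1cc(OC)c(OC)c(OC)c1
F2 | step 6 | methyl (2R)-3-methylidene-4-(3,4,5-trimethoxybenzoyl)-2-(3,4,5-trimethoxyphenyl)oxolane-4-carboxylate (both C4 epimers) | COC(=O)C1(C(=O)c2cc(OC)c(OC)c(OC)c2)CO[C@H](c2cc(OC)c(OC)c(OC)c2)C1=C
F3 | step 6 | methyl (2S,3S)-3-(hydroxymethyl)-4-(3,4,5-trimethoxybenzoyl)-2-(3,4,5-trimethoxyphenyl)oxolane-4-carboxylate (both C4 epimers) | COC(=O)C1(C(=O)c2cc(OC)c(OC)c(OC)c2)CO[C@H](c2cc(OC)c(OC)c(OC)c2)[C@@H]1CO
F4 | step 2 | (4R)-4-ethynyl-2,2-dimethyl-1,3-dioxolane | C#C[C@@H]1COC(C)(C)O1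
F5 | step 2 | 3-[(4R)-2,2-dimethyl-1,3-dioxolan-4-yl]prop-2-yn-1-ol | OCC#C[C@@H]1COC(C)(C)O1
F6 | step 5 | (2R,3Z)-5-(tert-butyldiphenylsilyloxy)-1,2-bis(trimethylsilyloxy)pent-3-ene | C[Si](C)(C)OC[C@H](O[Si](C)(C)C)/C=C\CO[Si](c1ccccc1)(c1ccccc1)C(C)(C)C
F7 | step 7 | {(2S,3S,4S)-3-[(tert-butyldiphenylsilyloxy)methyl]-2-(3,4,5-trimethoxyphenyl)oxolan-4-yl}(3,4,5-trimethoxyphenyl)methanol (both carbinol epimers) | OC(c1cc(OC)c(OC)c(OC)c1)[C@@H]1CO[C@H](c2cc(OC)c(OC)c(OC)c2)[C@@H]1CO[Si](c1ccccc1)(c1ccccc1)C(C)(C)C
F8 | step 7 | {(2S,3S,4S)-3-[(tert-butyldiphenylsilyloxy)methyl]-2-(3,4,5-trimethoxyphenyl)oxolan-4-yl}(3,4,5-trimethoxyphenyl)methanone | O=C(c1cc(OC)c(OC)c(OC)c1)[C@@H]1CO[C@H](c2cc(OC)c(OC)c(OC)c2)[C@@H]1CO[Si](c1ccccc1)(c1ccccc1)C(C)(C)C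
F9 | step 8 | (2S,3S,4R)-3-[(tert-butyldiphenylsilyloxy)methyl]-2-(3,4,5-trimethoxyphenyl)oxolane-4-carboxylic acid | OC(=O)[C@H]1CO[C@H](c2cc(OC)c(OC)c(OC)c2)[C@@H]1CO[Si](c1ccccc1)(c1ccccc1)C(C)(C)C
F10 | step 8 | S-ethyl (2S,3S,4R)-3-[(tert-butyldiphenylsilyloxy)methyl]-2-(3,4,5-trimethoxyphenyl)oxolane-4-carbothioate | CCSC(=O)[C@H]1CO[C@H](c2cc(OC)c(OC)c(OC)c2)[C@@H]1CO[Si](c1ccccc1)(c1ccccc1)C(C)(C)C
A1 | alternative 1 | methyl (2R)-3-methylidene-4-(3,4,5-trimethoxybenzoyl)-2-(3,4,5-trimethoxyphenyl)oxolane-4-carboxylate (one C4 epimer drawn) | COC(=O)[C@]1(C(=O)c2cc(OC)c(OC)c(OC)c2)CO[C@H](c2cc(OC)c(OC)c(OC)c2)C1=C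
A2 | alternative 1 | (1S)-1-(3,4,5-trimethoxyphenyl)prop-2-yn-1-ol | C#C[C@H](O)c1cc(OC)c(OC)c(OC)c1
A3 | alternative 1 | methyl 3-oxo-3-(3,4,5-trimethoxyphenyl)propanoate | COC(=O)CC(=O)c1cc(OC)c(OC)c(OC)c1
A4 | alternative 2 | {(2S,3S,4R)-3-[(tert-butyldimethylsilyloxy)methyl]-2-(3,4,5-trimethoxyphenyl)oxolan-4-yl}(3,4,5-trimethoxyphenyl)methanone | O=C(c1cc(OC)c(OC)c(OC)c1)[C@H]1CO[C@H](c2cc(OC)c(OC)c(OC)c2)[C@@H]1CO[Si](C)(C)C(C)(C)C
A5 | alternative 2 | 3-[(tert-butyldimethylsilyloxy)methyl]-4-hydroxy-2,4-bis(3,4,5-trimethoxyphenyl)oxan-5-yl methanesulfonate, hydroxyl cis to the mesylate, configuration as in the SMILES | CS(=O)(=O)O[C@H]1CO[C@H](c2cc(OC)c(OC)c(OC)c2)[C@H](CO[Si](C)(C)C(C)(C)C)[C@]1(O)c3cc(OC)c(OC)c(OC)c3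
A6 | alternative 3 | (4S,5S)-4-[(tert-butyldimethylsilyloxy)methyl]-5-(3,4,5-trimethoxyphenyl)oxolan-2-one (cis) | C1C(=O)O[C@H](c2cc(OC)c(OC)c(OC)c2)[C@@H]1CO[Si](C)(C)C(C)(C)C
A7 | alternative 3 | (2E)-4-(tert-butyldimethylsilyloxy)but-2-enal | O=C/C=C/CO[Si](C)(C)C(C)(C)C
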